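## Retrosynthetic overview

1. 14 ⇒ 13 ⇒ 12: the two benzyl ethers come off last. The benzylic carbinol carbon Cα (R) comes from chelation-controlled reduction of an α-benzyloxy ketone whose Cβ (S) is (S)-lactate. 12 ⇒ aryl bromide 8 + Weinreb amide 10 (bond C5–Cα).
2. 8 ⇒ spiro[2.5]octa-5,7-dien-4-one 7 ⇒ quinone diazide 5 + (E)-benzyl isoeugenol 6. The dihydrofuran ring (O1, C2, C3, C3a, C7a) is first laid down as the cyclopropane C3a–C3–C2, then takes in C7a and O1 (Cloke–Wilson ring expansion, three to five members) in the same flask.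
3. Enabling feature: O1–C7a=C3a of ring A is the enolate of a cyclohexadienone whose α-carbon C3a can serve as a carbene carbon, and C2 is benzylic to ring B with its para oxygen. In 7 the bond C3a–C2 therefore lies between a donor (ring B) and an acceptor (C7a=O1), and its heterolysis is paid for by aromatisation of ring A.
4. Stereochemistry: C3 from the chiral dirhodium catalyst; C2 from C3 by reversible, trans-selective closure (spiro epimers and any cis isomer converge); Cβ from the chiral pool; Cα from Cβ.
5. Order of rings: rings A and B are bought (ring A passes through the dienone level in 5 and 7); cyclopropane, then dihydrofuran ring, in step 4. 5 ⇒ 4-bromo-2-methoxyphenol 1 by nitration, reduction and diazotisation.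

Key step: step 4

Assumption: one enantiomer of Rh2(TCPTTL)4 (TCPTTL = N-tetrachlorophthaloyl-tert-leucinate) is taken to direct the carbene to the Re face of the methyl-bearing alkene carbon of 6. That enantiomer is found in a first screen, and the route is written for it.

## Route

Step 1
Reactants: 1 4-bromo-2-methoxyphenol
Product: 2 4-bromo-2-methoxy-6-nitrophenol
Conditions: HNO3 (65 %, 1.05 equiv), AcOH, 0–10 °C
Reagents that add atoms: nitric acid O[N+](=O)[O-]
Why: Electrophilic aromatic nitration: the free OH is the strongest director and its para position is blocked by Br, so the nitro group enters the one free ortho position C6, as in the nitration of other 4-substituted guaiacols.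

Step 2
Reactants: 2 4-bromo-2-methoxy-6-nitrophenol
Product: 3 2-amino-4-bromo-6-methoxyphenol
Conditions: H2 (1 atm), Pt/C (sulfided, 5 wt %), EtOAc, rt; used at once
Reagents that add atoms: none
Why: Catalytic hydrogenation of a nitroarene: sulfided platinum reduces NO2 to NH2 without hydrogenolysis of the C–Br bond.

Step 3
Reactants: 3 2-amino-4-bromo-6-methoxyphenol
Product: 5 4-bromo-6-diazo-2-methoxycyclohexa-2,4-dien-1-one, via diazonium chloride 4 (not isolated)
Conditions: NaNO2, aq HCl, 0 °C; then aq K2CO3, CH2Cl2, 0 °C, dark; kept as a dried solution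
Reagents that add atoms: sodium nitrite [Na+].[O-]N=O; hydrogen chloride Cl (chloride of intermediate 4 only)
Why: Diazotisation of an o-aminophenol followed by deprotonation of the o-hydroxydiazonium salt gives the neutral, extractable quinone diazide, a stabilised cyclic α-diazoketone.

Step 4
Reactants: 5 4-bromo-6-diazo-2-methoxycyclohexa-2,4-dien-1-one; 6 (E)-1-(benzyloxy)-2-methoxy-4-(prop-1-enyl)benzene (benzyl isoeugenol, crystalline E isomer)
Product: 8 (2S,3S)-2-[4-(benzyloxy)-3-methoxyphenyl]-5-bromo-7-methoxy-3-methyl-2,3-dihydro-1-benzofuran, via spirocyclopropyl dienone 7 (not isolated)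
Conditions: Rh2(TCPTTL)4 (1 mol %, enantiomer chosen for the 3S configuration of 8), 4 Å MS, PhCF3, 40 °C, slow addition of 5 (1.3 equiv) to 6 (1.0 equiv); then Sc(OTf)3 (5 mol %), MeCN co-solvent, rt, same flask
Reagents that add atoms: none
Why: Proposed new method: loss of N2 from 5 on the dirhodium catalyst gives an electrophilic quinoid carbene at C3a that adds [2+1] and suprafacially to the E-alkene of 6, the leading bond going to the methyl-bearing carbon because ring B stabilises the charge at the benzylic carbon, and this gives the trans-cyclopropane 7 as a mixture of spiro epimers; the closest known reaction types are the racemic dirhodium-catalysed cyclopropanation and formal [3+2] cycloaddition of alkenes with quinone diazides and the Cloke–Wilson rearrangement of cyclopropyl ketones to dihydrofurans. In 7 the bond C3a–C2 lies between the donor ring B and the acceptor dienone, so it ionises (spontaneously or on Sc(OTf)3) to a ring A phenoxide and a 4-benzyloxybenzyl cation of quinone methide character, and O1 closes on C2 in a 5-exo-trig mode, so that the three-membered ring C3a–C3–C2 grows by C7a and O1 into the dihydrofuran while ring A becomes aromatic. C3 is set by the catalyst, whose crown of four N-tetrachlorophthaloyl-tert-leucinate ligands should leave one approach to the flat carbene open and, in the appropriate enantiomer, admit the alkene with the Re face of its methyl-bearing carbon, and this centre is not touched again. C2 is set by C3, because closure anti to the methyl group is favoured kinetically and, since the bond C2–O1 re-ionises under Sc(OTf)3, also thermodynamically, so both spiro epimers of 7 and any cis isomer funnel into the trans (2S,3S) product. The step needs chemoselectivity for the alkene over the arenes and the benzylic C–H bonds of 6, which the high nucleophilicity of the 4-alkoxystyrene secures, while slow addition of 5 holds back carbene dimerisation and the use of 6 as the limiting partner leaves no alkene to trap the cation once the Lewis acid is added.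

Step 5
Reactants: 9 ethyl (S)-2-(benzyloxy)propanoate
Product: 10 (S)-2-(benzyloxy)-N-methoxy-N-methylpropanamide
Conditions: MeNH(OMe)·HCl, iPrMgCl, THF, −20 °C; aq NH4Cl
Reagents that add atoms: N,O-dimethylhydroxylamine hydrochloride CNOC.Cl
Why: Weinreb amide synthesis by aminolysis of the ester with the chloromagnesium amide made in the flask; at −20 °C the α-alkoxy stereocentre is not enolised, so (S) is kept.

Step 6
Reactants: 8 (2S,3S)-2-[4-(benzyloxy)-3-methoxyphenyl]-5-bromo-7-methoxy-3-methyl-2,3-dihydro-1-benzofuran; 10 (S)-2-(benzyloxy)-N-methoxy-N-methylpropanamide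
Product: 12 (2S)-2-(benzyloxy)-1-{(2S,3S)-2-[4-(benzyloxy)-3-methoxyphenyl]-7-methoxy-3-methyl-2,3-dihydro-1-benzofuran-5-yl}propan-1-one, via aryllithium 11 (not isolated)
Conditions: n-BuLi (1.05 equiv), THF, −78 °C; then 10, −78 °C; aq NH4Cl
Reagents that add atoms: n-butyllithium [Li]CCCC (lithium of intermediate 11 only)
Why: Bromine–lithium exchange and Weinreb ketone synthesis: the chelated tetrahedral adduct stops at the ketone level and shields the α-stereocentre from enolisation until the cold quench.

Step 7
Reactants: 12 (2S)-2-(benzyloxy)-1-{(2S,3S)-2-[4-(benzyloxy)-3-methoxyphenyl]-7-methoxy-3-methyl-2,3-dihydro-1-benzofuran-5-yl}propan-1-one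
Product: 13 (1R,2S)-2-(benzyloxy)-1-{(2S,3S)-2-[4-(benzyloxy)-3-methoxyphenyl]-7-methoxy-3-methyl-2,3-dihydro-1-benzofuran-5-yl}propan-1-ol
Conditions: Zn(BH4)2, Et2O, −78 to −20 °C; H2O
Reagents that add atoms: none
Why: Chelation-controlled (Cram chelate) hydride reduction: zinc ties the carbonyl O to the benzyloxy O in a five-membered chelate and hydride enters past H rather than CH3 of Cβ, which sets Cα as R (anti, erythro).

Step 8
Reactants: 13 (1R,2S)-2-(benzyloxy)-1-{(2S,3S)-2-[4-(benzyloxy)-3-methoxyphenyl]-7-methoxy-3-methyl-2,3-dihydro-1-benzofuran-5-yl}propan-1-ol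
Product: 14 (1R,2S)-1-[(2S,3S)-2-(4-hydroxy-3-methoxyphenyl)-7-methoxy-3-methyl-2,3-dihydro-1-benzofuran-5-yl]propane-1,2-diol
Conditions: H2 (1 atm), Pd/C (10 wt %), EtOAc/EtOH, rt, neutral, stopped at full conversion
Reagents that add atoms: none
Why: Catalytic hydrogenolysis of the aryl benzyl ether and the alkyl benzyl ether under neutral conditions: the unhindered primary benzylic C–O bonds should be cleaved ahead of the secondary ring bond C2–O1 and the Cα–OH bond, and no stereocentre is touched.

## Compound list

1 | 4-bromo-2-methoxyphenol | COc1cc(Br)ccc1O | starting material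
2 | 4-bromo-2-methoxy-6-nitrophenol | COc1cc(Br)cc([N+](=O)[O-])c1O | intermediate
3 | 2-amino-4-bromo-6-methoxyphenol | COc1cc(Br)cc(N)c1O | intermediate
4 | 5-bromo-2-hydroxy-3-methoxybenzenediazonium chloride | COc1cc(Br)cc([N+]#N)c1O.[Cl-] | intermediate
5 | 4-bromo-6-diazo-2-methoxycyclohexa-2,4-dien-1-one | COC1=CC(Br)=CC(=[N+]=[N-])C1=O | intermediate
6 | (E)-1-(benzyloxy)-2-methoxy-4-(prop-1-enyl)benzene | C/C=C/c1ccc(OCc2ccccc2)c(OC)c1 | starting material
7 | (1S,2R)-1-[4-(benzyloxy)-3-methoxyphenyl]-7-bromo-5-methoxy-2-methylspiro[2.5]octa-5,7-dien-4-one, both configurations at the spiro carbon | COC1=CC(Br)=CC2(C1=O)[C@H](C)[C@H]2c1ccc(OCc2ccccc2)c(OC)c1 | intermediate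
8 | (2S,3S)-2-[4-(benzyloxy)-3-methoxyphenyl]-5-bromo-7-methoxy-3-methyl-2,3-dihydro-1-benzofuran | COc1cc([C@H]2Oc3c(OC)cc(Br)cc3[C@@H]2C)ccc1OCc1ccccc1 | intermediate
9 | ethyl (S)-2-(benzyloxy)propanoate | C[C@H](OCc1ccccc1)C(=O)OCC | starting material
10 | (S)-2-(benzyloxy)-N-methoxy-N-methylpropanamide | C[C@H](OCc1ccccc1)C(=O)N(C)OC | intermediate
11 | {(2S,3S)-2-[4-(benzyloxy)-3-methoxyphenyl]-7-methoxy-3-methyl-2,3-dihydro-1-benzofuran-5-yl}lithium | COc1cc([C@H]2Oc3c(OC)cc([Li])cc3[C@@H]2C)ccc1OCc1ccccc1 | intermediate
12 | (2S)-2-(benzyloxy)-1-{(2S,3S)-2-[4-(benzyloxy)-3-methoxyphenyl]-7-methoxy-3-methyl-2,3-dihydro-1-benzofuran-5-yl}propan-1-one | COc1cc([C@H]2Oc3c(OC)cc(C(=O)[C@H](C)OCc4ccccc4)cc3[C@@H]2C)ccc1OCc1ccccc1 | intermediate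
13 | (1R,2S)-2-(benzyloxy)-1-{(2S,3S)-2-[4-(benzyloxy)-3-methoxyphenyl]-7-methoxy-3-methyl-2,3-dihydro-1-benzofuran-5-yl}propan-1-ol | COc1cc([C@H]2Oc3c(OC)cc([C@@H](O)[C@H](C)OCc4ccccc4)cc3[C@@H]2C)ccc1OCc1ccccc1 | intermediate
14 | (1R,2S)-1-[(2S,3S)-2-(4-hydroxy-3-methoxyphenyl)-7-methoxy-3-methyl-2,3-dihydro-1-benzofuran-5-yl]propane-1,2-diol | COc1cc([C@H]2Oc3c(OC)cc([C@@H](O)[C@H](C)O)cc3[C@@H]2C)ccc1O | target

## Step count and risks

Total step count: 8. Longest linear sequence: 7 (steps 1, 2, 3, 4, 6, 7, 8).

**Step 4.** Poor facial selectivity in the carbene transfer to the trans-disubstituted alkene would erode the enantiomeric purity at C3.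
- The fallback gives up catalyst control and sets out from 5 and 6.
- Achiral Rh2(OAc)4 is used in the known racemic formal [3+2] mode. This gives 7 together with the enantiomeric spirocyclopropyl dienone F1, and both are ring-expanded in the same flask with Sc(OTf)3.
- The racemate, 8 plus the (2R,3R)-bromide F2, is resolved by preparative chromatography on a cellulose tris(3,5-dimethylphenylcarbamate) phase.
- The fallback comes back to the route at 8.

**Step 7.** Erosion of chelate control by competing open-chain (Felkin–Anh) hydride delivery would give the threo epimer at Cα.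
- The fallback sets Cα in a C–C bond formation instead and sets out from 8 and 9.
- 9 is reduced with iBu2AlH (CH2Cl2, −78 °C) to (S)-2-(benzyloxy)propanal F3.
- 8 is lithiated to 11 and transmetalated with ClTi(OiPr)3 to the aryltitanium triisopropoxide F4. This reagent is too weakly Lewis acidic to chelate.
- F4 should therefore add to F3 under Felkin–Anh control to give the anti (1R,2S) alcohol. The fallback comes back to the route at 13.

**Step 8.** Competing hydrogenolysis of the other benzylic C–O bonds (loss of the Cα hydroxyl group, opening of C2–O1) may occur during the slower cleavage of the alkyl benzyl ether.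
- The fallback changes the order of events and sets out from 12.
- Debenzylation at the ketone stage (H2, Pd/C, EtOAc), where no benzylic carbinol exists, gives the dihydroxy ketone F5.
- Reduction of this free α-hydroxy ketone with excess Zn(BH4)2 through its zinc alkoxide chelate should give the anti diol, so the last step is a hydride reduction. The fallback comes back to the route at 14.

Further compounds
F1 | step 4 | (1R,2S)-1-[4-(benzyloxy)-3-methoxyphenyl]-7-bromo-5-methoxy-2-methylspiro[2.5]octa-5,7-dien-4-one, both configurations at the spiro carbon | COC1=CC(Br)=CC2(C1=O)[C@@H](C)[C@@H]2c1ccc(OCc2ccccc2)c(OC)c1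
F2 | step 4 | (2R,3R)-2-[4-(benzyloxy)-3-methoxyphenyl]-5-bromo-7-methoxy-3-methyl-2,3-dihydro-1-benzofuran | COc1cc([C@@H]2Oc3c(OC)cc(Br)cc3[C@H]2C)ccc1OCc1ccccc1
F3 | step 7 | (S)-2-(benzyloxy)propanal | C[C@H](OCc1ccccc1)C=O
F4 | step 7 | {(2S,3S)-2-[4-(benzyloxy)-3-methoxyphenyl]-7-methoxy-3-methyl-2,3-dihydro-1-benzofuran-5-yl}titanium triisopropoxide | COc1cc([C@H]2Oc3c(OC)cc([Ti](OC(C)C)(OC(C)C)OC(C)C)cc3[C@@H]2C)ccc1OCc1ccccc1
F5 | step 8 | (2S)-2-hydroxy-1-[(2S,3S)-2-(4-hydroxy-3-methoxyphenyl)-7-methoxy-3-methyl-2,3-dihydro-1-benzofuran-5-yl]propan-1-one | COc1cc([C@H]2Oc3c(OC)cc(C(=O)[C@H](C)O)cc3[C@@H]2C)ccc1O
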